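The flavanone is cut at the C2–C3 bond of the pyranone ring (ring C). The precursor is open-chain: an aryl diazomethyl ketone on ring A, which already carries the C6 side chain and whose less hindered ortho oxygen (future O1) bears the protected vanillyl CH2 group (future C2 plus ring B). A chiral dirhodium carboxylate makes the diazo carbon (future C3) a carbenoid that inserts into one enantiotopic C–H bond of this O1–CH2–aryl unit, closing ring C and setting C2 in one operation. The step exploits the hydridic C2–H bonds, activated by O1 and ring B, and the position of C3 next to the C4 ketone; it also fixes 6- versus 8-substitution.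

Key step: step 12

Assumption: one enantiomer of Rh2(PTTL)4, dirhodium tetrakis[N-phthaloyl-tert-leucinate], is taken to select the benzylic hydrogen that leads to the (2S) product; a trial run shows which one is to be used.

Step 1
Reactants: 1 geranyl acetate
Product: 2 (2E)-5-(3,3-dimethyloxiran-2-yl)-3-methylpent-2-en-1-yl acetate (racemic 6,7-epoxide)
Conditions: mCPBA (1.05 equiv), NaHCO3, CH2Cl2, 0 °C
Reagents that add atoms: 3-chloroperoxybenzoic acid (mCPBA), OOC(=O)c1cccc(Cl)c1
Why: Prilezhaev epoxidation should occur only at the remote, electron-rich 6,7-alkene because the 2,3-alkene is deactivated by the allylic acetate; the new stereocentre is racemic and is erased in step 2.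

Step 2
Reactants: 2 racemic 6,7-epoxygeranyl acetate
Product: 5 (2E,5E)-7-hydroxy-3,7-dimethylocta-2,5-dien-1-yl acetate, via hydroxy selenide 3 (not isolated), via selenoxide 4 (not isolated)
Conditions: PhSeSePh, NaBH4, EtOH, 0 °C to reflux; then 30% H2O2, THF, 0 °C to rt
Reagents that add atoms: none
Why: the phenylselenide anion should open the epoxide at the less substituted C6, and the selenoxide syn-elimination can only take a hydrogen from C5, which gives the (5E)-configured tertiary allylic alcohol (epoxide to allylic alcohol transposition by selenoxide elimination).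

Step 3
Reactants: 5 (2E,5E)-7-hydroxy-3,7-dimethylocta-2,5-dien-1-yl acetate
Product: 7 (2E,5E)-3,7-dimethyl-7-(triethylsilyloxy)octa-2,5-dien-1-ol, via silyl ether acetate 6 (not isolated)
Conditions: Et3SiOTf, 2,6-lutidine, CH2Cl2, −78 °C; then K2CO3, MeOH, 0 °C to rt
Reagents that add atoms: triethylsilyl trifluoromethanesulfonate, CC[Si](CC)(CC)OS(=O)(=O)C(F)(F)F
Why: silyl triflate silylation of the tertiary alcohol followed in the same flask by carbonate-catalysed methanolysis of the acetate should free only the primary allylic alcohol, since a tertiary triethylsilyl ether is stable to K2CO3 in methanol.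

Step 4
Reactants: 7 (2E,5E)-3,7-dimethyl-7-(triethylsilyloxy)octa-2,5-dien-1-ol
Product: 9 (2E,5E)-1-bromo-3,7-dimethyl-7-(triethylsilyloxy)octa-2,5-diene, via allylic mesylate 8 (not isolated)
Conditions: MsCl, Et3N, THF, −40 °C; then LiBr, THF, 0 °C
Reagents that add atoms: lithium bromide, [Li+].[Br-]
Why: mesylation and SN2 displacement by bromide under non-acidic conditions should give the primary allylic bromide without allylic shift, loss of the (2E) geometry or ionisation of the tertiary allylic silyl ether.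

Step 5
Reactants: 10 2,4,6-trihydroxyacetophenone (anhydrous, in excess); 9 allylic bromide
Product: 11 1-{2,4,6-trihydroxy-3-[(2E,5E)-3,7-dimethyl-7-(triethylsilyloxy)octa-2,5-dien-1-yl]phenyl}ethanone
Conditions: DBU, THF, 0 °C to rt
Reagents that add atoms: none
Why: C-alkylation of the ambident phloroglucinol-type phenoxide by a primary allylic bromide (SN2) should give the linear ring-allylated ketone with the alkene geometry retained, and the excess of 10 limits dialkylation.

Step 6
Reactants: 11 C-alkylated trihydroxyacetophenone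
Product: 12 1-{2,6-dihydroxy-3-[(2E,5E)-3,7-dimethyl-7-(triethylsilyloxy)octa-2,5-dien-1-yl]-4-(triisopropylsilyloxy)phenyl}ethanone
Conditions: iPr3SiCl (1.05 equiv), imidazole, CH2Cl2–DMF, 0 °C
Reagents that add atoms: chlorotriisopropylsilane, CC(C)[Si](Cl)(C(C)C)C(C)C
Why: the 4-hydroxyl, para to the acetyl group, is the most acidic phenol and is not engaged in a hydrogen bond to the carbonyl group, so selective monosilylation there is expected.

Step 7
Reactants: 13 vanillin
Product: 14 4-(tert-butyldimethylsilyloxy)-3-methoxybenzaldehyde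
Conditions: tBuMe2SiCl, imidazole, DMF, rt
Reagents that add atoms: tert-butylchlorodimethylsilane, CC(C)(C)[Si](C)(C)Cl
Why: standard silylation of a phenol with a silyl chloride and imidazole.

Step 8
Reactants: 14 silylated vanillin
Product: 15 [4-(tert-butyldimethylsilyloxy)-3-methoxyphenyl]methanol
Conditions: NaBH4, THF–MeOH, 0 °C
Reagents that add atoms: none
Why: borohydride reduction of the aldehyde is fast at 0 °C and should leave the aryl silyl ether intact.

Step 9
Reactants: 12 2,6-dihydroxy ketone; 15 benzylic alcohol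
Product: 16 1-{6-{[4-(tert-butyldimethylsilyloxy)-3-methoxyphenyl]methoxy}-2-hydroxy-3-[(2E,5E)-3,7-dimethyl-7-(triethylsilyloxy)octa-2,5-dien-1-yl]-4-(triisopropylsilyloxy)phenyl}ethanone
Conditions: PPh3, DIAD, THF, 0 °C to rt
Reagents that add atoms: none
Why: the Mitsunobu etherification should alkylate the 6-hydroxyl, which is flanked by a ring hydrogen, in preference to the 2-hydroxyl buried between the acetyl group and the side chain, and the neutral conditions leave all silyl ethers untouched.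

Step 10
Reactants: 16 mono-benzylated ketone
Product: 17 1-{2-(tert-butyldimethylsilyloxy)-6-{[4-(tert-butyldimethylsilyloxy)-3-methoxyphenyl]methoxy}-3-[(2E,5E)-3,7-dimethyl-7-(triethylsilyloxy)octa-2,5-dien-1-yl]-4-(triisopropylsilyloxy)phenyl}ethanone
Conditions: tBuMe2SiOTf, 2,6-lutidine, CH2Cl2, −20 to 0 °C
Reagents that add atoms: tert-butyldimethylsilyl trifluoromethanesulfonate, CC(C)(C)[Si](C)(C)OS(=O)(=O)C(F)(F)F
Why: the silyl triflate should silylate the remaining hindered, hydrogen-bonded phenol, and a silyl ether is chosen because it offers the later carbenoid neither a nucleophilic oxygen nor a C–H bond within reach.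

Step 11
Reactants: 17 fully protected methyl ketone
Product: 19 2-diazo-1-{2-(tert-butyldimethylsilyloxy)-6-{[4-(tert-butyldimethylsilyloxy)-3-methoxyphenyl]methoxy}-3-[(2E,5E)-3,7-dimethyl-7-(triethylsilyloxy)octa-2,5-dien-1-yl]-4-(triisopropylsilyloxy)phenyl}ethanone, via trifluoroacetyl diketone 18 (not isolated)
Conditions: LiN(SiMe3)2, THF, −78 °C; CF3CO2CH2CF3; aq. NH4Cl; then MsN3, Et3N, H2O, MeCN, rt
Reagents that add atoms: methanesulfonyl azide, CS(=O)(=O)N=[N+]=[N-]
Why: Claisen-type trifluoroacetylation of the kinetic methyl ketone enolate activates the methyl group for Regitz diazo transfer, in which the trifluoroacetyl group is split off to leave the diazomethyl ketone (detrifluoroacetylative diazo transfer).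

Step 12
Reactants: 19 diazomethyl ketone
Product: 20 (2S)-5-(tert-butyldimethylsilyloxy)-2-[4-(tert-butyldimethylsilyloxy)-3-methoxyphenyl]-6-[(2E,5E)-3,7-dimethyl-7-(triethylsilyloxy)octa-2,5-dien-1-yl]-7-(triisopropylsilyloxy)-2,3-dihydro-4H-chromen-4-one
Conditions: Rh2(PTTL)4 (1 mol %, whichever enantiomer leads to the 2S product), CH2Cl2, −20 to 0 °C, slow addition of 19, high dilution
Reagents that add atoms: none
Why: Loss of N2 from 19 at the divalent rhodium centre gives an electrophilic alpha-oxo carbenoid at the future C3, which inserts into a C–H bond of the O1–CH2–aryl group through a three-centre, hydride-transfer-like transition state, forming the C2–C3 bond and moving that hydrogen to C3. The closest known reaction type is the dirhodium-carboxylate-catalysed intramolecular C–H insertion of 2-alkoxyaryl diazomethyl ketones next to the ether oxygen, which gives chroman-4-ones and is enantioselective with chiral carboxylate ligands. Ring C closes by 1,6-insertion through a six-membered transition state (C3, C4, C4a, C8a, O1, C2); the usual five-membered mode is not available because the fifth atom is O1. The C2 stereocentre is set by the catalyst, whose chiral N-phthaloyl-tert-leucinate pocket selects one of the two enantiotopic benzylic hydrogens. The step needs C–H insertion to win over attack on the O1 lone pair (oxonium ylide formation and [1,2]-benzyl shift to a benzofuranone) and over reaction at the second ortho oxygen: the aryl ether oxygen is a weak donor, the benzylic C–H bond is made hydridic by O1 and the para-silyloxy ring B, the silyl ether on the 5-oxygen offers neither a reachable C–H bond nor a nucleophilic oxygen, and the side chain is meta to the acyl group and out of reach. Slow addition at high dilution should suppress carbene dimerisation and intermolecular cyclopropanation of the side-chain alkenes.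

Step 13
Reactants: 20 tetrasilylated flavanone
Product: 21 tomentodiplacone B, (2S)-5,7-dihydroxy-2-(4-hydroxy-3-methoxyphenyl)-6-[(2E,5E)-7-hydroxy-3,7-dimethylocta-2,5-dien-1-yl]-2,3-dihydro-4H-chromen-4-one
Conditions: Bu4NF, AcOH (1:1, excess), THF, 0 °C to rt
Reagents that add atoms: none
Why: acetic-acid-buffered fluoride should cleave the three aryl silyl ethers and the tertiary triethylsilyl ether without generating free phenoxide, so that neither base-induced ring opening of the flavanone (loss of the C2 configuration) nor ionisation of the tertiary allylic alcohol is expected.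

Compound list
1 | geranyl acetate, (2E)-3,7-dimethylocta-2,6-dien-1-yl acetate | CC(=O)OC/C=C(\C)CCC=C(C)C | starting material
2 | (2E)-5-(3,3-dimethyloxiran-2-yl)-3-methylpent-2-en-1-yl acetate (racemic) | CC(=O)OC/C=C(\C)CCC1OC1(C)C | intermediate
3 | (2E)-7-hydroxy-3,7-dimethyl-6-(phenylselanyl)oct-2-en-1-yl acetate (racemic, not isolated) | CC(=O)OC/C=C(\C)CCC([Se]c1ccccc1)C(C)(C)O | intermediate
4 | (2E)-7-hydroxy-3,7-dimethyl-6-(phenylseleninyl)oct-2-en-1-yl acetate (not isolated) | CC(=O)OC/C=C(\C)CCC([Se](=O)c1ccccc1)C(C)(C)O | intermediate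
5 | (2E,5E)-7-hydroxy-3,7-dimethylocta-2,5-dien-1-yl acetate | CC(=O)OC/C=C(\C)C/C=C/C(C)(C)O | intermediate
6 | (2E,5E)-3,7-dimethyl-7-(triethylsilyloxy)octa-2,5-dien-1-yl acetate (not isolated) | CC(=O)OC/C=C(\C)C/C=C/C(C)(C)O[Si](CC)(CC)CC | intermediate
7 | (2E,5E)-3,7-dimethyl-7-(triethylsilyloxy)octa-2,5-dien-1-ol | OC/C=C(\C)C/C=C/C(C)(C)O[Si](CC)(CC)CC | intermediate
8 | (2E,5E)-3,7-dimethyl-7-(triethylsilyloxy)octa-2,5-dien-1-yl methanesulfonate (not isolated) | CS(=O)(=O)OC/C=C(\C)C/C=C/C(C)(C)O[Si](CC)(CC)CC | intermediate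
9 | (2E,5E)-1-bromo-3,7-dimethyl-7-(triethylsilyloxy)octa-2,5-diene | BrC/C=C(\C)C/C=C/C(C)(C)O[Si](CC)(CC)CC | intermediate
10 | 2,4,6-trihydroxyacetophenone | CC(=O)c1c(O)cc(O)cc1O | starting material
11 | 1-{2,4,6-trihydroxy-3-[(2E,5E)-3,7-dimethyl-7-(triethylsilyloxy)octa-2,5-dien-1-yl]phenyl}ethanone | CC(=O)c1c(O)cc(O)c(C/C=C(\C)C/C=C/C(C)(C)O[Si](CC)(CC)CC)c1O | intermediate
12 | 1-{2,6-dihydroxy-3-[(2E,5E)-3,7-dimethyl-7-(triethylsilyloxy)octa-2,5-dien-1-yl]-4-(triisopropylsilyloxy)phenyl}ethanone | CC(=O)c1c(O)cc(O[Si](C(C)C)(C(C)C)C(C)C)c(C/C=C(\C)C/C=C/C(C)(C)O[Si](CC)(CC)CC)c1O | intermediate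
13 | vanillin, 4-hydroxy-3-methoxybenzaldehyde | COc1cc(C=O)ccc1O | starting material
14 | 4-(tert-butyldimethylsilyloxy)-3-methoxybenzaldehyde | COc1cc(C=O)ccc1O[Si](C)(C)C(C)(C)C | intermediate
15 | [4-(tert-butyldimethylsilyloxy)-3-methoxyphenyl]methanol | COc1cc(CO)ccc1O[Si](C)(C)C(C)(C)C | intermediate
16 | 1-{6-{[4-(tert-butyldimethylsilyloxy)-3-methoxyphenyl]methoxy}-2-hydroxy-3-[(2E,5E)-3,7-dimethyl-7-(triethylsilyloxy)octa-2,5-dien-1-yl]-4-(triisopropylsilyloxy)phenyl}ethanone | CC(=O)c1c(OCc2ccc(O[Si](C)(C)C(C)(C)C)c(OC)c2)cc(O[Si](C(C)C)(C(C)C)C(C)C)c(C/C=C(\C)C/C=C/C(C)(C)O[Si](CC)(CC)CC)c1O | intermediate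
17 | 1-{2-(tert-butyldimethylsilyloxy)-6-{[4-(tert-butyldimethylsilyloxy)-3-methoxyphenyl]methoxy}-3-[(2E,5E)-3,7-dimethyl-7-(triethylsilyloxy)octa-2,5-dien-1-yl]-4-(triisopropylsilyloxy)phenyl}ethanone | CC(=O)c1c(OCc2ccc(O[Si](C)(C)C(C)(C)C)c(OC)c2)cc(O[Si](C(C)C)(C(C)C)C(C)C)c(C/C=C(\C)C/C=C/C(C)(C)O[Si](CC)(CC)CC)c1O[Si](C)(C)C(C)(C)C | intermediate
18 | 4,4,4-trifluoro-1-(aryl)butane-1,3-dione, aryl as in 17 (not isolated) | O=C(CC(=O)c1c(OCc2ccc(O[Si](C)(C)C(C)(C)C)c(OC)c2)cc(O[Si](C(C)C)(C(C)C)C(C)C)c(C/C=C(\C)C/C=C/C(C)(C)O[Si](CC)(CC)CC)c1O[Si](C)(C)C(C)(C)C)C(F)(F)F | intermediate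
19 | 2-diazo-1-(aryl)ethanone, aryl as in 17 | [N-]=[N+]=CC(=O)c1c(OCc2ccc(O[Si](C)(C)C(C)(C)C)c(OC)c2)cc(O[Si](C(C)C)(C(C)C)C(C)C)c(C/C=C(\C)C/C=C/C(C)(C)O[Si](CC)(CC)CC)c1O[Si](C)(C)C(C)(C)C | intermediate
20 | (2S)-5-(tert-butyldimethylsilyloxy)-2-[4-(tert-butyldimethylsilyloxy)-3-methoxyphenyl]-6-[(2E,5E)-3,7-dimethyl-7-(triethylsilyloxy)octa-2,5-dien-1-yl]-7-(triisopropylsilyloxy)-2,3-dihydro-4H-chromen-4-one | COc1cc([C@@H]2CC(=O)c3c(cc(O[Si](C(C)C)(C(C)C)C(C)C)c(C/C=C(\C)C/C=C/C(C)(C)O[Si](CC)(CC)CC)c3O[Si](C)(C)C(C)(C)C)O2)ccc1O[Si](C)(C)C(C)(C)C | intermediate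
21 | tomentodiplacone B, (2S)-5,7-dihydroxy-2-(4-hydroxy-3-methoxyphenyl)-6-[(2E,5E)-7-hydroxy-3,7-dimethylocta-2,5-dien-1-yl]-2,3-dihydro-4H-chromen-4-one | COc1cc([C@@H]2CC(=O)c3c(cc(O)c(C/C=C(\C)C/C=C/C(C)(C)O)c3O)O2)ccc1O | target

Total step count: 13. Longest linear sequence: 11 steps (steps 1–6 and 9–13, from geranyl acetate 1 to 21); steps 7 and 8 form the ring B branch.

Steps most likely to fail

Step 12. The carbenoid may attack the lone pair of the benzyl ether oxygen instead of the C–H bond (oxonium ylide formation and [1,2]-benzyl shift), and the discrimination between the two enantiotopic benzylic hydrogens may be incomplete. The fallback sets out from 12 and comes back at 20; it closes ring C from the oxygen side and brings in ring B by asymmetric conjugate arylation. Mitsunobu reaction of 12 with allyl alcohol (PPh3, DIAD, THF), under the same steric control as step 9, should give the 6-O-allyl ether F1. Silylation of the hindered phenol (tBuMe2SiOTf, 2,6-lutidine) gives the allyl silyl ether F2, and Pd(PPh3)4 with morpholine removes the allyl group to give the 6-hydroxy ketone F3. Heating F3 with Me2NCH(OMe)2 in toluene gives the enaminone F4, which on brief treatment with dilute HCl in CH2Cl2 closes with loss of dimethylamine to the chromone F5. Conjugate addition of commercial [4-(tert-butyldimethylsilyloxy)-3-methoxyphenyl]boronic acid to C2 of F5 then gives 20. This uses Pd(OCOCF3)2, the enantiomer of the t-BuPyOx ligand that leads to the (2S) series, NH4PF6 and water in 1,2-dichloroethane at 60 °C.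

Step 5. The ambident tri-phenoxide may be alkylated on oxygen or more than once on carbon, so that mono-C-alkylation is inefficient. The fallback sets out from 10 (with 9 and 15 from the route) and comes back at 16, replacing steps 5, 6 and 9; it builds the aryl–allyl bond by cross-coupling. Silylation of 10 at the 4-hydroxyl (iPr3SiCl, imidazole) gives the 4-O-silyl diol F6. Mitsunobu reaction of F6 with 15 on one of its two equivalent hydroxyls gives the mono-ether F7, so the regiochemical question of step 9 does not arise. Iodination with N-iodosuccinimide ortho to the free hydroxyl gives the aryl iodide F8. Bromide 9 is converted with Bu3SnLi in THF at −78 °C into the allylstannane F9. Stille coupling of F8 with F9 (Pd2(dba)3, AsPh3, CuI, DMF), which should couple at the tin-bearing carbon, gives 16.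

Step 11. The tert-butyldimethylsilyl group on the ortho oxygen may migrate to the enolate oxygen, or enolisation of the hindered, twisted ketone may be incomplete. The fallback sets out from 17 and comes back at 19; it avoids a free enolate and makes the diazo group from an alpha-bromoketone. Soft enolisation of 17 (Me3SiOTf, Et3N, CH2Cl2, 0 °C) gives the trimethylsilyl enol ether F10. N-bromosuccinimide in THF at −78 °C gives the bromomethyl ketone F11. N,N'-ditosylhydrazine and DBU in THF at 0 °C convert F11 into 19.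

Further compounds
F1 | step 12 | 1-{6-(allyloxy)-2-hydroxy-3-[(2E,5E)-3,7-dimethyl-7-(triethylsilyloxy)octa-2,5-dien-1-yl]-4-(triisopropylsilyloxy)phenyl}ethanone | CC(=O)c1c(OCC=C)cc(O[Si](C(C)C)(C(C)C)C(C)C)c(C/C=C(\C)C/C=C/C(C)(C)O[Si](CC)(CC)CC)c1O
F2 | step 12 | 1-{6-(allyloxy)-2-(tert-butyldimethylsilyloxy)-3-[(2E,5E)-3,7-dimethyl-7-(triethylsilyloxy)octa-2,5-dien-1-yl]-4-(triisopropylsilyloxy)phenyl}ethanone | CC(=O)c1c(OCC=C)cc(O[Si](C(C)C)(C(C)C)C(C)C)c(C/C=C(\C)C/C=C/C(C)(C)O[Si](CC)(CC)CC)c1O[Si](C)(C)C(C)(C)C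
F3 | step 12 | 1-{2-(tert-butyldimethylsilyloxy)-6-hydroxy-3-[(2E,5E)-3,7-dimethyl-7-(triethylsilyloxy)octa-2,5-dien-1-yl]-4-(triisopropylsilyloxy)phenyl}ethanone | CC(=O)c1c(O)cc(O[Si](C(C)C)(C(C)C)C(C)C)c(C/C=C(\C)C/C=C/C(C)(C)O[Si](CC)(CC)CC)c1O[Si](C)(C)C(C)(C)C
F4 | step 12 | (2E)-3-(dimethylamino)-1-(aryl)prop-2-en-1-one, aryl as in F3 | CN(C)/C=C/C(=O)c1c(O)cc(O[Si](C(C)C)(C(C)C)C(C)C)c(C/C=C(\C)C/C=C/C(C)(C)O[Si](CC)(CC)CC)c1O[Si](C)(C)C(C)(C)C
F5 | step 12 | 5-(tert-butyldimethylsilyloxy)-6-[(2E,5E)-3,7-dimethyl-7-(triethylsilyloxy)octa-2,5-dien-1-yl]-7-(triisopropylsilyloxy)-4H-chromen-4-one | O=c1ccoc2cc(O[Si](C(C)C)(C(C)C)C(C)C)c(C/C=C(\C)C/C=C/C(C)(C)O[Si](CC)(CC)CC)c(O[Si](C)(C)C(C)(C)C)c12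
F6 | step 5 | 1-[2,6-dihydroxy-4-(triisopropylsilyloxy)phenyl]ethanone | CC(=O)c1c(O)cc(O[Si](C(C)C)(C(C)C)C(C)C)cc1O
F7 | step 5 | 1-{2-{[4-(tert-butyldimethylsilyloxy)-3-methoxyphenyl]methoxy}-6-hydroxy-4-(triisopropylsilyloxy)phenyl}ethanone | CC(=O)c1c(OCc2ccc(O[Si](C)(C)C(C)(C)C)c(OC)c2)cc(O[Si](C(C)C)(C(C)C)C(C)C)cc1O
F8 | step 5 | 1-{6-{[4-(tert-butyldimethylsilyloxy)-3-methoxyphenyl]methoxy}-2-hydroxy-3-iodo-4-(triisopropylsilyloxy)phenyl}ethanone | CC(=O)c1c(OCc2ccc(O[Si](C)(C)C(C)(C)C)c(OC)c2)cc(O[Si](C(C)C)(C(C)C)C(C)C)c(I)c1O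
F9 | step 5 | tributyl[(2E,5E)-3,7-dimethyl-7-(triethylsilyloxy)octa-2,5-dien-1-yl]stannane | CCCC[Sn](CCCC)(CCCC)C/C=C(\C)C/C=C/C(C)(C)O[Si](CC)(CC)CC
F10 | step 11 | trimethylsilyl enol ether of 17, 1-(aryl)-1-(trimethylsilyloxy)ethene | C=C(O[Si](C)(C)C)c1c(OCc2ccc(O[Si](C)(C)C(C)(C)C)c(OC)c2)cc(O[Si](C(C)C)(C(C)C)C(C)C)c(C/C=C(\C)C/C=C/C(C)(C)O[Si](CC)(CC)CC)c1O[Si](C)(C)C(C)(C)C
F11 | step 11 | 2-bromo-1-(aryl)ethanone, aryl as in 17 | BrCC(=O)c1c(OCc2ccc(O[Si](C)(C)C(C)(C)C)c(OC)c2)cc(O[Si](C(C)C)(C(C)C)C(C)C)c(C/C=C(\C)C/C=C/C(C)(C)O[Si](CC)(CC)CC)c1O[Si](C)(C)C(C)(C)C
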